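**Retrosynthetic overview**

1. Target 14 is a cis-fused 3,7-dioxabicyclo[3.3.0]octane (ring A: C1–C2–O3–C4–C5; ring B: C5–C6–O7–C8–C1) with a tertiary OH at C1, an endo aryl at C2 (trans to that OH) and an exo aryl at C6.
2. Enabling feature: C2 of ring A is both the carbon α to ring oxygen O3 and the neighbour of carbinol carbon C1. The trans C1(OH)/C2(aryl) pair is therefore the retron of an anti (SN2) opening, at acetal carbon C2, of the C1–C2 epoxide of a ring A enol ether (O3–C2H=C1); the cis ring fusion fixed by C5–H dictates the epoxide face.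
3. Key disconnection: the C2–aryl bond, giving bicyclic enol ether 9 (only C5 and C6 stereogenic) plus an aryl cuprate from 4-bromoveratrole 10. Enol ether 9 comes from lactol 7 by dehydration, and 7 from exocyclic vinylsilane 5 by unmasking C2 as an aldehyde that the C4 hydroxyl traps to close ring A.
4. Ring B comes from a Cp2TiCl-mediated radical 5-exo-dig cyclisation of epoxy propargyl ether 4 (C5–C1 bond, C5 relayed from C6). Ether 4 comes from a Sharpless kinetic resolution of allylic alcohol 2 (C6, the only stereocenter set by catalysis), made from veratraldehyde 1.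
5. Order of ring formation: ring B (step 4), ring A (step 5), then the C1 hydroxyl, the C2 stereocenter and the C2–aryl bond together in step 7.

Key step: step 7

Remark on the chemistry: the alkene geometry of 5, the oxirane configurations of 6 and the anomeric configuration of 7 and 8 are left open, because all of them are erased by step 6.

**Step 1**
Reactants: 1 3,4-dimethoxybenzaldehyde
Product: 2 rac-1-(3,4-dimethoxyphenyl)prop-2-en-1-ol
Conditions: CH2=CHMgBr (1.2 equiv), THF, −78 → 0 °C; then H2O
Reagents that add atoms: vinylmagnesium bromide, C=C[Mg]Br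
Why: Grignard 1,2-addition to an aryl aldehyde; the new carbinol center (future C6) is formed as a racemate on purpose and is resolved and fixed in step 2.

**Step 2**
Reactants: 2 rac-1-(3,4-dimethoxyphenyl)prop-2-en-1-ol
Product: 3 (S)-(3,4-dimethoxyphenyl)[(2R)-oxiran-2-yl]methanol
Conditions: Ti(OiPr)4 (0.2 equiv), L-(+)-diisopropyl tartrate (0.25 equiv), t-BuOOH (0.55 equiv, isooctane), 4 Å MS, CH2Cl2, −20 °C, stopped near half conversion
Reagents that add atoms: tert-butyl hydroperoxide, CC(C)(C)OO
Why: Sharpless kinetic resolution by asymmetric epoxidation: with the L-(+)-tartrate catalyst the (R)-enantiomer of 2 should be the fast-reacting one and be epoxidised to the anti (erythro) epoxy alcohol, so the benzylic center that becomes C6 is fixed by catalyst control (at most half of 2 can be converted; (S)-2 stays behind and is separated), while the oxirane configuration is of no consequence later.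

**Step 3**
Reactants: 3 (S)-(3,4-dimethoxyphenyl)[(2R)-oxiran-2-yl]methanol
Product: 4 {3-[(S)-(3,4-dimethoxyphenyl)((2R)-oxiran-2-yl)methoxy]prop-1-yn-1-yl}trimethylsilane
Conditions: NaH (1.2 equiv), Bu4NI (cat.), 3-bromo-1-(trimethylsilyl)prop-1-yne (1.3 equiv), THF, 0 °C → rt
Reagents that add atoms: 3-bromo-1-(trimethylsilyl)prop-1-yne, C[Si](C)(C)C#CCBr
Why: Williamson etherification of the secondary alkoxide with an activated propargylic bromide installs C8, C1 and C2 (as a silyl-capped alkyne); no stereocenter is touched, and fast O-alkylation at low temperature should keep ahead of Payne migration of the epoxide.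

**Step 4**
Reactants: 4 {3-[(S)-(3,4-dimethoxyphenyl)((2R)-oxiran-2-yl)methoxy]prop-1-yn-1-yl}trimethylsilane
Product: 5 [(2R,3S)-2-(3,4-dimethoxyphenyl)-4-[(trimethylsilyl)methylidene]oxolan-3-yl]methanol
Conditions: Cp2TiCl2 (2.3 equiv), Zn dust, THF, rt, slow addition of the green Cp2TiCl solution to 4; then 1 M HCl
Reagents that add atoms: none
Why: Nugent–RajanBabu reductive epoxide opening: Cp2TiCl (trivalent titanium) cleaves the oxirane to the secondary C5 radical with a titanium alkoxide on C4, which should close ring B by 5-exo-dig addition to the silylalkyne (C5–C1 bond) before it is reduced; the alkenyl radical is then reduced and protonated, and C5 is set trans to the C6 aryl group by substrate control through a chair-like transition state with the aryl group pseudo-equatorial, the epoxide stereocenter having been erased at the radical stage.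

**Step 5**
Reactants: 5 [(2R,3S)-2-(3,4-dimethoxyphenyl)-4-[(trimethylsilyl)methylidene]oxolan-3-yl]methanol
Product: 7 (1S,5S,6R)-6-(3,4-dimethoxyphenyl)-3,7-dioxabicyclo[3.3.0]octan-2-ol (lactol; both anomers), via spiro-epoxysilane 6 (not isolated)
Conditions: mCPBA (1.1 equiv), Na2HPO4, CH2Cl2, 0 °C; then HClO4 (cat.), THF–H2O, rt
Reagents that add atoms: meta-chloroperoxybenzoic acid, OOC(=O)c1cccc(Cl)c1; water, O
Why: Prilezhaev epoxidation of the vinylsilane followed by acid hydrolysis of the α,β-epoxysilane (the classical vinylsilane-to-carbonyl unmasking: opening at the silicon-bearing carbon, then Peterson-type loss of Me3SiOH) should give the C2 aldehyde, which epimerises at C1 as needed and is trapped by the C4 hydroxyl as the cis-fused lactol of ring A (5-exo-trig addition to the carbonyl), the only strain-free mode of closure.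

**Step 6**
Reactants: 7 (1S,5S,6R)-6-(3,4-dimethoxyphenyl)-3,7-dioxabicyclo[3.3.0]octan-2-ol
Product: 9 (5S,6R)-6-(3,4-dimethoxyphenyl)-3,7-dioxabicyclo[3.3.0]oct-1-ene, via anomeric mesylate 8 (not isolated)
Conditions: MsCl (1.5 equiv), Et3N (4 equiv), CH2Cl2, −40 °C → reflux; aq. NaHCO3 wash, Et3N-deactivated silica
Reagents that add atoms: none
Why: Anomeric sulfonylation and base-mediated elimination (the standard furanoid glycal synthesis from 2-deoxy lactols) should give the enol ether; the bridgehead C1–H is the only β-hydrogen, so the double bond can only form between C1 and C2, and no stereocenter is created.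

**Step 7**
Reactants: 9 (5S,6R)-6-(3,4-dimethoxyphenyl)-3,7-dioxabicyclo[3.3.0]oct-1-ene; 10 4-bromo-1,2-dimethoxybenzene
Product: 14 (1R,2R,5S,6R)-2,6-bis(3,4-dimethoxyphenyl)-3,7-dioxabicyclo[3.3.0]octan-1-ol, via convex-face epoxide 11 (not isolated), via aryllithium 12 (not isolated), via lithium diarylcuprate 13 (not isolated)
Conditions: (a) 9, dimethyldioxirane (1.1 equiv, acetone), CH2Cl2, −78 → 0 °C, volatiles removed cold; (b) 10 (6 equiv), n-BuLi (6 equiv), THF–Et2O, −78 °C, then CuI (3 equiv), −40 °C; (c) crude 11 in THF added to 13, −78 → −30 °C; aq. NH4Cl/NH3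
Reagents that add atoms: dimethyldioxirane, CC1(C)OO1
Why: Dimethyldioxirane should transfer oxygen in a concerted way to the electron-rich C1=C2 enol ether of ring A, and only on the face that carries H-5 (the convex face) because a trans-fused bicyclo[3.3.0] skeleton is out of reach, which fixes C1 as the future (R)-carbinol in epoxide 11; cuprate 13 should then open the oxirane at acetal carbon C2 in an SN2 manner, anti to the departing epoxide oxygen, so that the C2–aryl bond is formed, the C1 tertiary alkoxide is set free and the aryl group lands on the concave face, trans to the hydroxyl. The closest known reaction type is the two-stage C-aryl glycoside synthesis from glycals: dioxirane epoxidation to a 1,2-anhydro sugar and opening at the anomeric carbon by a Gilman diarylcuprate with inversion. No ring of the product is closed in this step; the transient oxirane is formed by [2+1] oxygen-atom transfer and is opened again. Both new stereocenters come from substrate control: C1 from the facial bias imposed by C5 through the ring fusion, C2 from stereospecific inversion relative to the C1–O bond. The step needs attack at C2 and not at C1, which the O3 lone pair (activation of C2) and the fully substituted C1 secure, and it needs the SN2 path to outrun ionisation to the O3=C2 oxocarbenium ion, which would be captured from the convex face and give the C2 epimer; a soft, weakly Lewis acidic cuprate in ether at low temperature is chosen for that reason over a Grignard reagent or a Friedel–Crafts arene.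

**Compound list**

1 | 3,4-dimethoxybenzaldehyde (veratraldehyde) | COc1ccc(C=O)cc1OC | starting material
2 | rac-1-(3,4-dimethoxyphenyl)prop-2-en-1-ol | COc1ccc(C(O)C=C)cc1OC | intermediate
3 | (S)-(3,4-dimethoxyphenyl)[(2R)-oxiran-2-yl]methanol (anti epoxy alcohol) | COc1ccc([C@H](O)[C@H]2CO2)cc1OC | intermediate
4 | {3-[(S)-(3,4-dimethoxyphenyl)((2R)-oxiran-2-yl)methoxy]prop-1-yn-1-yl}trimethylsilane | COc1ccc([C@H](OCC#C[Si](C)(C)C)[C@H]2CO2)cc1OC | intermediate
5 | [(2R,3S)-2-(3,4-dimethoxyphenyl)-4-[(trimethylsilyl)methylidene]oxolan-3-yl]methanol (2,3-trans; E/Z mixture) | COc1ccc([C@@H]2OCC(=C[Si](C)(C)C)[C@H]2CO)cc1OC | intermediate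
6 | [(6R,7S)-6-(3,4-dimethoxyphenyl)-2-(trimethylsilyl)-1,5-dioxaspiro[2.4]heptan-7-yl]methanol (spiro-epoxysilane, oxirane epimers; not isolated) | COc1ccc([C@@H]2OCC3(OC3[Si](C)(C)C)[C@H]2CO)cc1OC | intermediate
7 | (1S,5S,6R)-6-(3,4-dimethoxyphenyl)-3,7-dioxabicyclo[3.3.0]octan-2-ol (cis-fused lactol, exo aryl, both anomers) | COc1ccc([C@@H]2OC[C@H]3C(O)OC[C@H]32)cc1OC | intermediate
8 | (1S,5S,6R)-6-(3,4-dimethoxyphenyl)-3,7-dioxabicyclo[3.3.0]octan-2-yl methanesulfonate (not isolated) | COc1ccc([C@@H]2OC[C@H]3C(OS(C)(=O)=O)OC[C@H]32)cc1OC | intermediate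
9 | (5S,6R)-6-(3,4-dimethoxyphenyl)-3,7-dioxabicyclo[3.3.0]oct-1-ene (ring A enol ether) | COc1ccc([C@@H]2OCC3=COC[C@H]32)cc1OC | intermediate
10 | 4-bromo-1,2-dimethoxybenzene (4-bromoveratrole) | COc1ccc(Br)cc1OC | starting material
11 | (1R,2S,5S,6R)-6-(3,4-dimethoxyphenyl)-1,2-epoxy-3,7-dioxabicyclo[3.3.0]octane (epoxide oxygen cis to H-5; not isolated) | COc1ccc([C@@H]2OC[C@@]34O[C@@H]3OC[C@H]42)cc1OC | intermediate
12 | (3,4-dimethoxyphenyl)lithium (not isolated) | COc1ccc([Li])cc1OC | intermediate
13 | lithium bis(3,4-dimethoxyphenyl)cuprate (not isolated) | [Li+].COc1ccc([Cu-]c2ccc(OC)c(OC)c2)cc1OC | intermediate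
14 | (1R,2R,5S,6R)-2,6-bis(3,4-dimethoxyphenyl)-3,7-dioxabicyclo[3.3.0]octan-1-ol | COc1ccc([C@H]2OC[C@H]3[C@H](c4ccc(OC)c(OC)c4)OC[C@@]23O)cc1OC | target

**Step count and risks**

Total step count: 7. Longest linear sequence: 7 steps (1 → 14); 10 enters in step 7.

Steps most likely to fail, in order of risk:

Step 7. Epoxide 11 has a fully substituted C1 and an acetal carbon C2, so it may ionise to the O3=C2 oxocarbenium ion (helped by lithium salts) before SN2 attack. The aryl group would then be delivered to the convex face (C2 epimer), or the epoxide would rearrange. The fallback sets out from lactol 7 and returns at 14. Lactol 7 is oxidised with PhI(OAc)2 and catalytic TEMPO to lactone (1S,5S,6R)-6-(3,4-dimethoxyphenyl)-3,7-dioxabicyclo[3.3.0]octan-2-one F1. F1 is hydroxylated at C1 on its convex face (KHMDS, then 2-(phenylsulfonyl)-3-phenyloxaziridine, THF, −78 °C) to give α-hydroxy lactone (1R,5S,6R)-6-(3,4-dimethoxyphenyl)-1-hydroxy-3,7-dioxabicyclo[3.3.0]octan-2-one F2. Aryllithium 12 (from 10 and n-BuLi, about 2.5 equiv, THF, −78 °C) adds to the lactone carbonyl of F2 to give hemiketal (1R,5S,6R)-2,6-bis(3,4-dimethoxyphenyl)-3,7-dioxabicyclo[3.3.0]octane-1,2-diol F3. Ionic reduction of F3 with Et3SiH and BF3·OEt2 in CH2Cl2 at −78 °C should deliver hydride to the aryl-substituted oxocarbenium ion from the convex face, which places the aryl group endo and gives 14.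

Step 2. The Lewis acidic titanium tartrate complex may ionise the electron-rich benzylic C–O bond of 2 or 3 (racemisation, allylic transposition, ether exchange), which would erode enantiomeric purity. The fallback sets out from 2 and returns at 5. Lipase-mediated kinetic resolution (Candida antarctica lipase B, vinyl acetate, MTBE, 30 °C) should acylate the (R)-enantiomer to (R)-1-(3,4-dimethoxyphenyl)prop-2-en-1-yl acetate F4. Methanolysis (K2CO3, MeOH) gives (R)-1-(3,4-dimethoxyphenyl)prop-2-en-1-ol F5. Etherification under the conditions of step 3 gives enyne ether {3-[(R)-1-(3,4-dimethoxyphenyl)prop-2-en-1-yloxy]prop-1-yn-1-yl}trimethylsilane F6. mCPBA (NaHCO3, CH2Cl2, rt) epoxidises the terminal alkene to epoxy ether F7, a mixture of oxirane epimers that both lead to the same C5 radical. Cyclisation under the conditions of step 4 then gives 5.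

Step 6. Elimination toward the bridgehead C1–H may stall at the anomeric chloride, or the acid-labile enol ether may be hydrolysed or oligomerised by the ammonium salts. The fallback sets out from 7 and returns at 9. Selenoglycosidation of 7 (PhSeH, BF3·OEt2, CH2Cl2, −20 °C, attack on the convex face) gives phenyl selenoglycoside (1S,5S,6R)-6-(3,4-dimethoxyphenyl)-2-(phenylselanyl)-3,7-dioxabicyclo[3.3.0]octane F8. Oxidation (t-BuOOH, i-Pr2NEt, CH2Cl2, 0 °C → rt) gives selenoxide F9, whose syn elimination with the cis C1–H should give 9.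

Further compounds

F1 | step 7 | (1S,5S,6R)-6-(3,4-dimethoxyphenyl)-3,7-dioxabicyclo[3.3.0]octan-2-one | COc1ccc([C@@H]2OC[C@H]3C(=O)OC[C@H]32)cc1OC
F2 | step 7 | (1R,5S,6R)-6-(3,4-dimethoxyphenyl)-1-hydroxy-3,7-dioxabicyclo[3.3.0]octan-2-one | COc1ccc([C@@H]2OC[C@@]3(O)C(=O)OC[C@H]32)cc1OC
F3 | step 7 | (1R,5S,6R)-2,6-bis(3,4-dimethoxyphenyl)-3,7-dioxabicyclo[3.3.0]octane-1,2-diol (hemiketal, both anomers) | COc1ccc([C@@H]2OC[C@@]3(O)C(O)(c4ccc(OC)c(OC)c4)OC[C@H]32)cc1OC
F4 | step 2 | (R)-1-(3,4-dimethoxyphenyl)prop-2-en-1-yl acetate | COc1ccc([C@H](OC(C)=O)C=C)cc1OC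
F5 | step 2 | (R)-1-(3,4-dimethoxyphenyl)prop-2-en-1-ol | COc1ccc([C@H](O)C=C)cc1OC
F6 | step 2 | {3-[(R)-1-(3,4-dimethoxyphenyl)prop-2-en-1-yloxy]prop-1-yn-1-yl}trimethylsilane | COc1ccc([C@H](OCC#C[Si](C)(C)C)C=C)cc1OC
F7 | step 2 | {3-[(S)-(3,4-dimethoxyphenyl)(oxiran-2-yl)methoxy]prop-1-yn-1-yl}trimethylsilane (oxirane epimers) | COc1ccc([C@H](OCC#C[Si](C)(C)C)C2CO2)cc1OC
F8 | step 6 | (1S,5S,6R)-6-(3,4-dimethoxyphenyl)-2-(phenylselanyl)-3,7-dioxabicyclo[3.3.0]octane | COc1ccc([C@@H]2OC[C@H]3C([Se]c4ccccc4)OC[C@H]32)cc1OC
F9 | step 6 | (1S,5S,6R)-6-(3,4-dimethoxyphenyl)-2-(phenylseleninyl)-3,7-dioxabicyclo[3.3.0]octane | COc1ccc([C@@H]2OC[C@H]3C([Se](=O)c4ccccc4)OC[C@H]32)cc1OC
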